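**Plan**

- Retrosynthetic cuts, in order: the five benzyl C–O bonds; the C2–C3 bond of the dihydrofuran ring (back to a diaryl carbene at C3, stored as hydrazone and ketone); the O–CH2 bond of the ortho 4-(benzyloxy)benzyl ether; the C3–C3a bond (aryllithium plus aldehyde); the ring A C–Br bond; the ethylene bridge (alkene, then Wittig).
- Forward: a Wittig reaction joins ring A (the benzo ring) to ring D (the phenethyl aryl) and diimide saturates the bridge; bromination and lithiation attach C3 with ring C (the 3,5-dioxygenated aryl) as a diaryl ketone; the oxygen ring is the only ring made and closes in the penultimate step.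
- Enabling feature: C2 carries O1 and the para-oxygenated ring B, so in the open form it is the CH2 of an electron-rich benzyl aryl ether on the ring A oxygen. Its hydridic C–H lies five atoms from C3 (C3–C3a–C7a–O1–C2), the geometry of a 1,5-insertion of a carbene at C3.
- The ketone carbonyl is also a handle: chelation to it singles out the one ortho benzyl ether among five, which is exchanged for the 4-(benzyloxy)benzyl group that supplies C2 and ring B.
- Stereochemistry: the target is the 2,3-cis isomer (2S,3R). Both centres arise in the ring closure; the chiral dirhodium carboxylate sets C3 (R), and the insertion sets C2 (S) cis to it as the kinetic product. All later conditions are neutral, so C2 should not epimerise to the trans isomer.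

Key step: step 9

Assumption: Rh2(R-PTAD)4, dirhodium tetrakis[(R)-(1-adamantyl)(phthalimido)acetate], is taken to deliver the (2S,3R) enantiomer; if the antipode forms, Rh2(S-PTAD)4 is used in the same procedure.

**Step 1**
Reactants: 1 3,5-bis(benzyloxy)benzaldehyde; 2 [4-(benzyloxy)benzyl]triphenylphosphonium chloride
Product: 4 tri-O-benzyl stilbene (E/Z mixture), via phosphonium ylide 3 (not isolated)
Conditions: KOt-Bu (1.1 equiv), THF, 0 °C; then 1, 0 °C to rt
Reagents that add atoms: none
Why: Wittig olefination; the semi-stabilised benzylic ylide should add cleanly to the aromatic aldehyde, and the E/Z mixture is of no consequence because the alkene is saturated in step 2.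

**Step 2**
Reactants: 4 tri-O-benzyl stilbene (E/Z mixture)
Product: 5 tri-O-benzyl dihydroresveratrol (the bibenzyl)
Conditions: TsNHNH2 (excess, in portions), NaOAc, THF/H2O, reflux
Reagents that add atoms: none
Why: Diimide reduction; diimide generated in situ from the sulfonyl hydrazide transfers two hydrogens to the C=C in a concerted syn fashion and cannot hydrogenolyse benzyl ethers, both alkene isomers converge on the same bibenzyl, and no stereocentre arises.

**Step 3**
Reactants: 5 tri-O-benzyl dihydroresveratrol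
Product: 6 ring A monobromide (bromine ortho to the ethylene bridge)
Conditions: NBS (1.0 equiv), MeCN/CH2Cl2, 0 °C, dark
Reagents that add atoms: N-bromosuccinimide, O=C1CCC(=O)N1Br
Why: Electrophilic aromatic bromination; ring A, with two ether oxygens and an alkyl group, is by far the most electron-rich ring, and its position next to the bridge (ortho to one oxygen, para to the other) should react in preference to the shielded position between the two ether groups, as in 5-alkylresorcinol diethers, the two such positions being equivalent.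

**Step 4**
Reactants: 6 ring A monobromide; 1 3,5-bis(benzyloxy)benzaldehyde
Product: 8 racemic diarylmethanol (carbinol carbon between ring A and ring C), via aryllithium 7 (not isolated)
Conditions: n-BuLi (1.05 equiv), THF, −78 °C; then 1, −78 °C to 0 °C; then H2O
Reagents that add atoms: none
Why: Bromine–lithium exchange at −78 °C should outrun deprotonation of the benzyl ether CH2 groups, and the aryllithium adds 1,2 to the aldehyde; the new carbinol centre is racemic and is erased in step 5.

**Step 5**
Reactants: 8 racemic diarylmethanol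
Product: 9 pentabenzyl diaryl ketone
Conditions: Dess–Martin periodinane, CH2Cl2, 0 °C to rt
Reagents that add atoms: none
Why: Dess–Martin oxidation of a doubly benzylic secondary alcohol proceeds under nearly neutral conditions that should leave all benzyl ethers intact.

**Step 6**
Reactants: 9 pentabenzyl diaryl ketone
Product: 10 2-hydroxy diaryl ketone (ring A oxygen ortho to the carbonyl set free)
Conditions: MgBr2·OEt2 (3 equiv), toluene/Et2O, 80 °C; then 1 M HCl
Reagents that add atoms: none
Why: Chelation-controlled ether cleavage; magnesium binds the carbonyl oxygen and the ortho ether oxygen in a six-membered chelate, so bromide attacks only that benzylic CH2, while the four benzyl ethers that cannot chelate (para, meta or remote) should survive.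

**Step 7**
Reactants: 10 2-hydroxy diaryl ketone; 11 4-(benzyloxy)benzyl chloride
Product: 12 diaryl ketone carrying the ortho 4-(benzyloxy)benzyl ether
Conditions: K2CO3, KI (cat.), DMF, 60 °C
Reagents that add atoms: none
Why: Williamson ether synthesis; the single free phenoxide, although hydrogen-bonded to the carbonyl, should be O-alkylated by the reactive benzylic chloride in DMF, and no stereocentre is involved.

**Step 8**
Reactants: 12 diaryl ketone carrying the ortho 4-(benzyloxy)benzyl ether
Product: 13 diaryl ketone hydrazone (mixture of C=N isomers)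
Conditions: N2H4·H2O (excess), AcOH (cat.), n-BuOH, 110 °C
Reagents that add atoms: hydrazine (used as the hydrate), NN
Why: Hydrazone formation by condensation; excess hydrazine and heat should overcome the shielding by the two ortho substituents, and both C=N isomers lead to the same diazo compound in step 9.

**Step 9**
Reactants: 13 diaryl ketone hydrazone
Product: 15 (2S,3R)-cis-2,3-diaryl-2,3-dihydrobenzofuran pentabenzyl ether, via diaryldiazomethane 14 (not isolated)
Conditions: MnO2 (activated, 8 equiv), MgSO4, CH2Cl2, 0 °C, filter; then Rh2(R-PTAD)4 (1 mol %), CH2Cl2, 0 °C to rt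
Reagents that add atoms: none
Why: MnO2 dehydrogenates the hydrazone to diaryldiazomethane 14, which loses N2 on the divalent rhodium carboxylate dimer to give a donor/donor carbene at the future C3; this electrophilic carbene takes a hydride from the ether CH2 five atoms away (C3–C3a–C7a–O1–CH2) and the rhodium-bound C3 then collapses onto the O1=C2 oxocarbenium carbon inside the same catalyst pocket, a net 1,5-C–H insertion that forms the C2–C3 bond. The closest known reaction type is the enantioselective intramolecular C–H insertion of hydrazone-derived donor/donor rhodium carbenes into benzyl aryl ethers, which gives cis-2,3-diaryl-2,3-dihydrobenzofurans. The one ring formed, the five-membered oxygen ring fused to ring A, closes by this formal 1,5-insertion, in its stepwise limit a 5-endo-trig attack of C3 on the oxocarbenium. C3 (R) is set by the chiral phthalimido-adamantyl carboxylate ligands, which distinguish the two faces of the carbene, and C2 (S) follows as the kinetic cis partner because hydride transfer and C–C bond formation occur on the same face before the oxocarbenium can rotate. The step needs site selectivity over the other 1,5-related C–H bonds, those of the chain CH2 attached to ring D, and this should be secured by the ether oxygen and the para-alkoxy ring B, which make the OCH2 hydrogens far more hydridic; the plain benzyl ethers are para, meta or remote to the carbene and cannot reach it.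

**Step 10**
Reactants: 15 (2S,3R)-cis-2,3-diaryl-2,3-dihydrobenzofuran pentabenzyl ether
Product: 16 target CNP0174555.1
Conditions: H2 (1 atm), 10% Pd/C, EtOAc/MeOH, rt
Reagents that add atoms: none
Why: Catalytic hydrogenolysis should cleave the five primary benzyl C–O bonds as toluene under neutral conditions, whereas the secondary, hindered C2–O1 bond of a 2-aryl-2,3-dihydrobenzofuran normally survives ambient-pressure hydrogenation and no acid or base is present to epimerise C2.

**Compound list**

1 | 3,5-bis(benzyloxy)benzaldehyde | O=Cc1cc(OCc2ccccc2)cc(OCc2ccccc2)c1 | starting material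
2 | [4-(benzyloxy)benzyl]triphenylphosphonium chloride | [Cl-].c1ccccc1[P+](c1ccccc1)(c1ccccc1)Cc1ccc(OCc2ccccc2)cc1 | starting material
3 | {[4-(benzyloxy)phenyl]methylidene}triphenylphosphorane (ylide from 2) | c1ccccc1P(c1ccccc1)(c1ccccc1)=Cc1ccc(OCc2ccccc2)cc1 | intermediate
4 | 1,3-bis(benzyloxy)-5-{2-[4-(benzyloxy)phenyl]ethenyl}benzene (E/Z mixture) | C(=Cc1ccc(OCc2ccccc2)cc1)c1cc(OCc2ccccc2)cc(OCc2ccccc2)c1 | intermediate
5 | 1,3-bis(benzyloxy)-5-{2-[4-(benzyloxy)phenyl]ethyl}benzene | C(Cc1ccc(OCc2ccccc2)cc1)c1cc(OCc2ccccc2)cc(OCc2ccccc2)c1 | intermediate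
6 | 1,5-bis(benzyloxy)-2-bromo-3-{2-[4-(benzyloxy)phenyl]ethyl}benzene | C(Cc1ccc(OCc2ccccc2)cc1)c1cc(OCc2ccccc2)cc(OCc2ccccc2)c1Br | intermediate
7 | aryllithium from 6 (lithium in place of bromine) | C(Cc1ccc(OCc2ccccc2)cc1)c1cc(OCc2ccccc2)cc(OCc2ccccc2)c1[Li] | intermediate
8 | racemic [3,5-bis(benzyloxy)phenyl](2,4-bis(benzyloxy)-6-{2-[4-(benzyloxy)phenyl]ethyl}phenyl)methanol | C(Cc1ccc(OCc2ccccc2)cc1)c1cc(OCc2ccccc2)cc(OCc2ccccc2)c1C(O)c1cc(OCc2ccccc2)cc(OCc2ccccc2)c1 | intermediate
9 | [3,5-bis(benzyloxy)phenyl](2,4-bis(benzyloxy)-6-{2-[4-(benzyloxy)phenyl]ethyl}phenyl)methanone | C(Cc1ccc(OCc2ccccc2)cc1)c1cc(OCc2ccccc2)cc(OCc2ccccc2)c1C(=O)c1cc(OCc2ccccc2)cc(OCc2ccccc2)c1 | intermediate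
10 | (4-(benzyloxy)-2-hydroxy-6-{2-[4-(benzyloxy)phenyl]ethyl}phenyl)[3,5-bis(benzyloxy)phenyl]methanone | C(Cc1ccc(OCc2ccccc2)cc1)c1cc(OCc2ccccc2)cc(O)c1C(=O)c1cc(OCc2ccccc2)cc(OCc2ccccc2)c1 | intermediate
11 | 4-(benzyloxy)benzyl chloride, 1-(benzyloxy)-4-(chloromethyl)benzene | ClCc1ccc(OCc2ccccc2)cc1 | starting material
12 | (4-(benzyloxy)-2-{[4-(benzyloxy)phenyl]methoxy}-6-{2-[4-(benzyloxy)phenyl]ethyl}phenyl)[3,5-bis(benzyloxy)phenyl]methanone | C(Cc1ccc(OCc2ccccc2)cc1)c1cc(OCc2ccccc2)cc(OCc2ccc(OCc3ccccc3)cc2)c1C(=O)c1cc(OCc2ccccc2)cc(OCc2ccccc2)c1 | intermediate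
13 | hydrazone of ketone 12 (C=N–NH2, both geometric isomers) | C(Cc1ccc(OCc2ccccc2)cc1)c1cc(OCc2ccccc2)cc(OCc2ccc(OCc3ccccc3)cc2)c1C(=NN)c1cc(OCc2ccccc2)cc(OCc2ccccc2)c1 | intermediate
14 | diaryldiazomethane from 13 (C=N2 in place of C=N–NH2) | C(Cc1ccc(OCc2ccccc2)cc1)c1cc(OCc2ccccc2)cc(OCc2ccc(OCc3ccccc3)cc2)c1C(=[N+]=[N-])c1cc(OCc2ccccc2)cc(OCc2ccccc2)c1 | intermediate
15 | (2S,3R)-6-(benzyloxy)-2-[4-(benzyloxy)phenyl]-3-[3,5-bis(benzyloxy)phenyl]-4-{2-[4-(benzyloxy)phenyl]ethyl}-2,3-dihydro-1-benzofuran (2,3-cis) | C(c1ccccc1)Oc1ccc(CCc2cc(OCc3ccccc3)cc3c2[C@@H](c2cc(OCc4ccccc4)cc(OCc4ccccc4)c2)[C@@H](c2ccc(OCc4ccccc4)cc2)O3)cc1 | intermediate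
16 | 5-[(2S,3R)-6-hydroxy-2-(4-hydroxyphenyl)-4-[2-(4-hydroxyphenyl)ethyl]-2,3-dihydro-1-benzofuran-3-yl]benzene-1,3-diol (2,3-cis), CNP0174555.1 | Oc1ccc(CCc2cc(O)cc3c2[C@@H](c2cc(O)cc(O)c2)[C@@H](c2ccc(O)cc2)O3)cc1 | target

**Totals**

Total step count: 10. Longest linear sequence: 10 steps (1 to 16); compounds 1, 2 and 11 are purchased, and 1 is used in steps 1 and 4.

**Steps most likely to fail**

Step 9. The carbene may insert into the benzylic C–H of the phenethyl chain (the other 1,5 site), may dimerise to the azine, or may be poorly discriminated by the catalyst because both ortho positions of the carbene-bearing ring are substituted, which would erode the cis (2S,3R) selectivity. The fallback sets out from ketone 12 and returns at target 16. Lithium 2,2,6,6-tetramethylpiperidide (LiTMP, THF, −78 °C to rt) deprotonates the OCH2 of the ortho ether, and the carbanion adds to the ketone carbonyl (an aldol-type closure that forms the same C2–C3 bond) to give the 3-hydroxy-2,3-dihydrobenzofuran F1. Acid-catalysed dehydration (TsOH, toluene, 60 °C) gives the 2,3-diarylbenzofuran pentabenzyl ether F2. Hydrogenation over Pd/C in EtOH first removes the benzyl groups to give the pentahydroxy benzofuran F3, and under raised hydrogen pressure should add hydrogen syn across C2=C3 to give the cis-dihydrobenzofuran as a racemate, that is 16 together with its (2R,3S) enantiomer F4. Preparative HPLC on a chiral stationary phase then delivers 16.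

Step 8. Condensation may stall at a carbonyl shielded by two ortho substituents, or the forcing conditions may lead to azine formation. The fallback sets out from ketone 12 and returns at hydrazone 13 by activating the carbonyl as a thiocarbonyl. Lawesson's reagent (toluene, 100 °C) converts 12 into the diaryl thioketone F5. A thioketone reacts with nitrogen nucleophiles far more readily than the parent ketone, so N2H4·H2O in EtOH/THF at rt should give 13 with loss of hydrogen sulfide.

Step 10. Over-reduction may open the C2–O1 bond once ring B carries a free para-hydroxyl, or C2 may epimerise to the trans isomer through reversible ionisation of that bond on the catalyst. The fallback sets out from ketone 9, where neither a stereocentre nor the oxygen ring is at risk, and returns at target 16 through a fluoride-labile protecting-group set. Hydrogenolysis of 9 (H2, 1 atm, Pd/C, EtOAc/MeOH) gives the pentahydroxy ketone F6. TIPSCl and imidazole in DMF silylate the four free phenols but not the 2-hydroxyl, which is held in a hydrogen bond to the carbonyl, giving the tetrakis(triisopropylsilyl) ether F7. A Mitsunobu reaction (PPh3, DIAD, THF) with 4-(triisopropylsilyloxy)benzyl alcohol F8 (from 4-hydroxybenzyl alcohol, NaH then TIPSCl) installs the insertion site and gives the silyl-protected ketone F9. Condensation with hydrazine as in step 8 gives the hydrazone F10, MnO2 oxidation gives the diazo compound F11, and the same rhodium-catalysed C–H insertion gives the cis-(2S,3R) pentakis(triisopropylsilyl) ether F12. Desilylation with Et3N·3HF in THF, a non-basic fluoride source, gives 16.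

**Further compounds**

F1 | step 9 | 6-(benzyloxy)-2-[4-(benzyloxy)phenyl]-3-[3,5-bis(benzyloxy)phenyl]-4-{2-[4-(benzyloxy)phenyl]ethyl}-2,3-dihydro-1-benzofuran-3-ol (mixture of stereoisomers) | C(c1ccccc1)Oc1ccc(CCc2cc(OCc3ccccc3)cc3c2C(O)(c2cc(OCc4ccccc4)cc(OCc4ccccc4)c2)C(c2ccc(OCc4ccccc4)cc2)O3)cc1
F2 | step 9 | 6-(benzyloxy)-2-[4-(benzyloxy)phenyl]-3-[3,5-bis(benzyloxy)phenyl]-4-{2-[4-(benzyloxy)phenyl]ethyl}-1-benzofuran | C(c1ccccc1)Oc1ccc(CCc2cc(OCc3ccccc3)cc3oc(-c4ccc(OCc5ccccc5)cc4)c(-c4cc(OCc5ccccc5)cc(OCc5ccccc5)c4)c23)cc1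
F3 | step 9 | 5-{6-hydroxy-2-(4-hydroxyphenyl)-4-[2-(4-hydroxyphenyl)ethyl]-1-benzofuran-3-yl}benzene-1,3-diol | Oc1ccc(CCc2cc(O)cc3oc(-c4ccc(O)cc4)c(-c4cc(O)cc(O)c4)c23)cc1
F4 | step 9 | 5-[(2R,3S)-6-hydroxy-2-(4-hydroxyphenyl)-4-[2-(4-hydroxyphenyl)ethyl]-2,3-dihydro-1-benzofuran-3-yl]benzene-1,3-diol (enantiomer of 16) | Oc1ccc(CCc2cc(O)cc3c2[C@H](c2cc(O)cc(O)c2)[C@H](c2ccc(O)cc2)O3)cc1
F5 | step 8 | (4-(benzyloxy)-2-{[4-(benzyloxy)phenyl]methoxy}-6-{2-[4-(benzyloxy)phenyl]ethyl}phenyl)[3,5-bis(benzyloxy)phenyl]methanethione | C(Cc1ccc(OCc2ccccc2)cc1)c1cc(OCc2ccccc2)cc(OCc2ccc(OCc3ccccc3)cc2)c1C(=S)c1cc(OCc2ccccc2)cc(OCc2ccccc2)c1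
F6 | step 10 | {2,4-dihydroxy-6-[2-(4-hydroxyphenyl)ethyl]phenyl}(3,5-dihydroxyphenyl)methanone | Oc1ccc(CCc2cc(O)cc(O)c2C(=O)c2cc(O)cc(O)c2)cc1
F7 | step 10 | [3,5-bis(triisopropylsilyloxy)phenyl]{2-hydroxy-4-(triisopropylsilyloxy)-6-[2-(4-(triisopropylsilyloxy)phenyl)ethyl]phenyl}methanone | CC(C)[Si](C(C)C)(C(C)C)Oc1ccc(CCc2cc(O[Si](C(C)C)(C(C)C)C(C)C)cc(O)c2C(=O)c2cc(O[Si](C(C)C)(C(C)C)C(C)C)cc(O[Si](C(C)C)(C(C)C)C(C)C)c2)cc1
F8 | step 10 | 4-(triisopropylsilyloxy)benzyl alcohol | OCc1ccc(O[Si](C(C)C)(C(C)C)C(C)C)cc1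
F9 | step 10 | [3,5-bis(triisopropylsilyloxy)phenyl]{4-(triisopropylsilyloxy)-2-{[4-(triisopropylsilyloxy)phenyl]methoxy}-6-[2-(4-(triisopropylsilyloxy)phenyl)ethyl]phenyl}methanone | CC(C)[Si](C(C)C)(C(C)C)Oc1ccc(CCc2cc(O[Si](C(C)C)(C(C)C)C(C)C)cc(OCc3ccc(O[Si](C(C)C)(C(C)C)C(C)C)cc3)c2C(=O)c2cc(O[Si](C(C)C)(C(C)C)C(C)C)cc(O[Si](C(C)C)(C(C)C)C(C)C)c2)cc1
F10 | step 10 | hydrazone of ketone F9 | CC(C)[Si](C(C)C)(C(C)C)Oc1ccc(CCc2cc(O[Si](C(C)C)(C(C)C)C(C)C)cc(OCc3ccc(O[Si](C(C)C)(C(C)C)C(C)C)cc3)c2C(=NN)c2cc(O[Si](C(C)C)(C(C)C)C(C)C)cc(O[Si](C(C)C)(C(C)C)C(C)C)c2)cc1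
F11 | step 10 | diaryldiazomethane from F10 | CC(C)[Si](C(C)C)(C(C)C)Oc1ccc(CCc2cc(O[Si](C(C)C)(C(C)C)C(C)C)cc(OCc3ccc(O[Si](C(C)C)(C(C)C)C(C)C)cc3)c2C(=[N+]=[N-])c2cc(O[Si](C(C)C)(C(C)C)C(C)C)cc(O[Si](C(C)C)(C(C)C)C(C)C)c2)cc1
F12 | step 10 | (2S,3R)-3-[3,5-bis(triisopropylsilyloxy)phenyl]-6-(triisopropylsilyloxy)-2-[4-(triisopropylsilyloxy)phenyl]-4-[2-(4-(triisopropylsilyloxy)phenyl)ethyl]-2,3-dihydro-1-benzofuran (2,3-cis) | CC(C)[Si](C(C)C)(C(C)C)Oc1ccc(CCc2cc(O[Si](C(C)C)(C(C)C)C(C)C)cc3c2[C@@H](c2cc(O[Si](C(C)C)(C(C)C)C(C)C)cc(O[Si](C(C)C)(C(C)C)C(C)C)c2)[C@@H](c2ccc(O[Si](C(C)C)(C(C)C)C(C)C)cc2)O3)cc1
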